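## Structural features

The target is a germacrane-type bicycle. A ten-membered carbocycle (C1–C10) is fused trans at C1 and C10 to an α-methylene-γ-butyrolactone (ring O, C12, C11, C10, C1) whose exocyclic alkene is C11=C13. The carbocycle holds a skipped diene: two Z-trisubstituted alkenes, C3=C4 and C6=C7, share the doubly allylic C5 methylene and carry methyl groups on C3 and C7. Four stereocentres stand in a row: C8 (R, acylated oxygen), C9 (S, free hydroxyl), C10 (R) and C1 (R). The C8 and C9 oxygens are anti, the C9 hydroxyl is syn to C1 across the C9–C10 bond, and C9 and C2 leave the lactone on opposite faces. The C8 oxygen carries a (2R,3R)-2,3-epoxy-2-methylbutanoyl group with two further stereocentres; its methyl groups are trans, as in angelic acid. Fragile groups are the methylene lactone (conjugate acceptor, able to translactonise to the C9 hydroxyl), the epoxy ester (acid, acyl migration to C9) and the 1,4-diene (alkene migration, oxidation at C5). The real difficulty is twofold: two Z-trisubstituted alkenes that no simple olefination guarantees, and closure of a ten-membered ring with control of C9 and C10. The key step uses the fact that C3 is the methyl-bearing end of a Z alkene: a cis-1,2-dialkylcyclopropanol with its carbinol carbon at C3, its ring CH at C4 and its ring CH2 as the future C3 methyl is a latent form of exactly this unit.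

## Logic of the disconnections

**28 to 27.** The C9–C10 bond of the ten-membered ring is cut; the alkene goes back from C11=C13 to C10=C11 and tin is placed on C13. This one bond creates C9 and C10 together and delivers the methylene lactone without a separate methylenation. The bicycle becomes an open chain that ends in a flat butenolide and an aldehyde. The forward step must run through an open transition state (C9 hydroxyl syn to C1), follow Felkin–Anh addition to the α-acyloxy aldehyde (C8/C9 anti), attack the butenolide face away from C2, and use a Lewis acid that spares the epoxy ester.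

**27 to 26, then to 21 and 25.** The acyl–oxygen bond at C8 is cut and C9 is taken back to a silyl ether. Acylating before ring closure lets the cyclisation end at 28 with no protecting-group steps after it. The gain is a diol derivative and a five-carbon acid. The forward steps must tell the primary C9 hydroxyl from the secondary C8 hydroxyl, and must oxidise C9 without passing through a free hydroxy ester (acyl migration) and without epimerising C8.

**25 to 24, 23 and 22.** The two epoxide C–O bonds and the oxidation level of the carboxyl carbon are cut back. The acid is made enantiopure on its own, because epoxidation of an angelate already on the diene could not be selective. The demand is reagent control of the epoxide face.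

**21 to 20, 19 and 18.** The C13–Sn bond goes back to C13–Br, the silyl ether to the diol, the diol to the acetonide. Tin is brought in only after the single acidic step. The substitution must occur at C13 and not at C10.

**18 to 17, then to 15 and 16.** The C10=C11 bond (metathesis) and the C12–O ester bond are cut. The lactone then comes from an allylic alcohol and a commercial acid. Ring closure between the vinyl group and the acrylate must outrun any event at the two trisubstituted alkenes.

**15 to 14.** The C1–C10 bond is cut. C1 is remote from C8, so it must be set by a catalyst; the vinyl donor must be non-basic because 14 is a β,γ-unsaturated aldehyde.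

**14 to 13 and 12.** Only the oxidation level and the protecting group at C1 change.

**12 to 11 and 9.** The C3 methyl goes back to CH2Br, and the C3=C4 alkene goes back to the cyclopropane by reconnecting C4 to C14 and restoring the C3–O bond. This stores the Z geometry as the cis relationship of two ring substituents. The forward steps need a concerted disrotatory opening, bromide capture at the primary terminus and direct (SN2) hydride delivery.

**9 to 2 and 8.** The C3–C4 and C3–C14 bonds are cut. A three-carbon ester and a six-carbon diene remain, and the stereocentres of the ring need no absolute control. The forward step must give the cis-dialkyl ring and must touch only the terminal alkene.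

**8 to 5 and 6, and 5 to 3.** The C6=C7 alkene is cut (Wittig), then the C7–methyl bond. The α-oxygen of 5 is relied on to place C5 cis to C8; C8 must not epimerise.

**2 to 1.** The O–Si bond is cut.

## Other disconnections considered

**Alternative 1:** The cut is the C9–C10 bond, as the ring-forming event of a plan organised around it. Forward, BF3·OEt2 would activate the aldehyde of the open-chain stannyl butenolide A1, C10 would attack C9 in an SE2' sense, and the macrocyclic methylene lactone A2 (free C9 hydroxyl, C8 4-methoxybenzyl ether) would result.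
- In its favour: ring, two stereocentres and the exocyclic alkene come from one mild operation. The intrinsic preferences (open transition state, Felkin–Anh, attack anti to the C1 substituent) all point to the natural configuration. The benzyl-type ether is inert to the Lewis acid.
- Against it here: the step says nothing about the two Z-trisubstituted alkenes, which A1 must already contain, so the hard stereochemical problem is only moved. The ether at C8 costs four operations after A2 (silylation of C9, oxidative debenzylation, acylation, desilylation). Tin is stoichiometric.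
- Comparison: the chosen route uses this same type of closure in step 20, so on the ring-forming event the alternative is the equal of the chosen plan. On robustness of the cyclisation substrate it is the better, because A1 has no epoxide. Mechanistically it is a polar addition, whereas the chosen key step is an organotitanium ring construction followed by a stereospecific electrocyclic opening; only the latter fixes an alkene geometry. In step count the alternative is longer by the four protecting-group steps.

**Alternative 2:** Retrosynthetically a bond is added: C3 is joined to C8, which turns the ten-membered ring into the cis-decalin hydroxy mesylate A3. Forward, KH would deprotonate the tertiary C8 alcohol and the alkoxide would expel the C4 mesylate through the antiperiplanar C3–C8 bond (Grob fragmentation) to give the Z,Z-dienone A4.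
- In its favour: no macrocyclisation and no high dilution. The C3=C4 geometry is dictated by the rigid relative configuration of A3, and the C6=C7 alkene is Z by construction because it sits in a six-membered ring.
- Against it here: A3 needs six stereocentres, three of which (C3, C4, C8) are destroyed. C8 emerges as a ketone conjugated with C6=C7 and must be reduced with control next to C9 in a flexible ring. The lactone still has to be made from the C11 side chain and the ester attached.
- Comparison: both plans store the C3=C4 geometry in a ring and release it by a stereospecific, orbital-controlled cleavage. The fragmentation is the better of the two in ring formation, since it makes the medium ring and secures both alkenes in one step. It is worse in the stereochemical budget (C8 is kept from the chiral pool in the chosen plan but must be remade here) and in step economy, since building A3 and finishing from A4 should take more steps than the chain route.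

**Alternative 3:** The cut is the C5–C6 bond at the doubly allylic methylene. Forward, zerovalent palladium would add oxidatively to the primary Z-allylic chloride of the seco compound A5, the Z-alkenylstannane at C6 would transmetalate, and reductive elimination would close the ring to A6, the C9 triethylsilyl ether of the target (Stille-type coupling).
- In its favour: closure at an unhindered CH2 under neutral conditions that the lactone, the epoxy ester and all stereocentres tolerate. The stannane couples with retention. Only a desilylation follows.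
- Against it here: the allylpalladium intermediate from a Z-allylic chloride can equilibrate toward the E form, which puts the C3=C4 geometry at risk, and coupling at C3 instead of C5 is possible. A5 needs both Z alkenes made beforehand with functional handles. Ten-membered ring closure by cross-coupling is demanding.
- Comparison: in steps after ring closure the alternative is the equal of the chosen plan (one deprotection against none), and in mildness of the closing step it is the better (no Lewis acid near the epoxide). Mechanistically it is weakest where the chosen plan is strongest: the cyclopropanol opening fixes the Z geometry irreversibly, the allylpalladium complex can lose it. No advantage in total step count is expected, since the Z-allylic chloride and the Z-alkenylstannane each need their own stereoselective synthesis.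

Key step: step 4

Assumption: C14 denotes the carbon that is the terminal CH2 of 8, the ring CH2 of 9 and finally the methyl on C3.
Remark: bromide 11 is E by the sequence rules (CH2Br outranks the C2 arm) although its two chain arms are cis; the dioxolane carbon is S in 3–5 and R from 8 on with no change in space.

## Route

Step 1
Reactants: 1 methyl 3-hydroxypropanoate
Product: 2 methyl 3-[(tert-butyldimethylsilyl)oxy]propanoate
Conditions: TBSCl, imidazole, CH2Cl2, 0 °C → rt
Reagents that add atoms: tert-butyl(chloro)dimethylsilane, CC(C)(C)[Si](C)(C)Cl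
Why: Silyl ether formation at a primary alcohol; the ester is untouched and the silyl ether later tolerates the Grignard reagent and titanium.

Step 2
Reactants: 3 methyl (4S)-2,2-dimethyl-1,3-dioxolane-4-carboxylate
Product: 5 1-[(4S)-2,2-dimethyl-1,3-dioxolan-4-yl]ethan-1-one, via Weinreb amide 4 (not isolated)
Conditions: MeNH(OMe)·HCl, iPrMgCl, THF, −20 °C; then MeMgBr, −20 → 0 °C; aq. NH4Cl
Reagents that add atoms: methylmagnesium bromide, C[Mg]Br; N,O-dimethylhydroxylamine hydrochloride, CNOC.Cl (its atoms stay in 4 only)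
Why: Weinreb ketone synthesis in one flask: the magnesium amide converts the ester into the N-methoxy-N-methylamide, and MeMgBr adds once because the chelated tetrahedral intermediate survives until work-up; low temperature should protect the α-stereocentre.

Step 3
Reactants: 6 but-3-enyl(triphenyl)phosphonium bromide; 5 1-[(4S)-2,2-dimethyl-1,3-dioxolan-4-yl]ethan-1-one
Product: 8 (4R)-4-[(2Z)-hexa-2,5-dien-2-yl]-2,2-dimethyl-1,3-dioxolane, via phosphorus ylide 7 (not isolated)
Conditions: 6, KN(SiMe3)2, THF, 0 °C; then 5, −78 °C → rt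
Reagents that add atoms: none
Why: Wittig olefination of an α-alkoxy methyl ketone with a non-stabilised ylide, a class known to place the new chain cis to the oxygenated carbon, here C5 cis to C8 (Z); the lithium-free base and low temperature favour kinetic control and limit enolisation of 5.

Step 4
Reactants: 2 methyl 3-[(tert-butyldimethylsilyl)oxy]propanoate; 8 (4R)-4-[(2Z)-hexa-2,5-dien-2-yl]-2,2-dimethyl-1,3-dioxolane
Product: 9 (1S,2R)-1-{2-[(tert-butyldimethylsilyl)oxy]ethyl}-2-{(2Z)-3-[(4R)-2,2-dimethyl-1,3-dioxolan-4-yl]but-2-en-1-yl}cyclopropan-1-ol (drawn; formed together with its (1R,2S) cis isomer)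
Conditions: Ti(OiPr)4 (1.0 equiv), c-C6H11MgCl (4 equiv, added over 2 h), THF, 20 °C; aq. NH4Cl
Reagents that add atoms: none
Why: Ti(OiPr)4 and two equivalents of c-C6H11MgCl give a dicyclohexyltitanium species that loses cyclohexane to form a cyclohexene complex of divalent titanium (a titanacyclopropane), and the bound cyclohexene is displaced by the terminal alkene of 8 because a monosubstituted alkene binds more strongly. The new titanacyclopropane inserts the ester carbonyl of 2 into its less hindered Ti–CH2 bond (first skeletal bond, C3–C14), methoxide leaves the oxatitanacyclopentane, and the resulting β-titanio ketone closes by addition of the secondary C4–Ti bond to the ketone (second bond, C3–C4). This closure of the three-membered ring is a 3-exo-trig process. The closest known reaction type is the Kulinkovich hydroxycyclopropanation in its alkene-exchange variant, established for intermolecular coupling of esters with terminal alkenes under these reagents. The two new stereocentres, C3 and C4, are controlled relative to each other by the cyclic transition state of the closure, in which titanium bridges the carbonyl oxygen and C4 so that the C5 arm ends trans to oxygen and therefore cis to the C2 arm; their absolute sense is not set by the remote C8 centre, which is harmless because both cis isomers give the same alkene in step 5. The step needs the cis-dialkyl relationship, secured by this mechanism, and reaction at the terminal alkene only, secured by the failure of the trisubstituted C6=C7 alkene to exchange onto titanium. Slow addition of the Grignard reagent keeps its concentration low and disfavours plain double alkylation of the ester; the silyl ether and the acetonide are inert to both reagents.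

Step 5
Reactants: 9 (1S,2R)-1-{2-[(tert-butyldimethylsilyl)oxy]ethyl}-2-{(2Z)-3-[(4R)-2,2-dimethyl-1,3-dioxolan-4-yl]but-2-en-1-yl}cyclopropan-1-ol
Product: 11 (4R)-4-[(2Z,5E)-6-(bromomethyl)-8-[(tert-butyldimethylsilyl)oxy]octa-2,5-dien-2-yl]-2,2-dimethyl-1,3-dioxolane, via cyclopropyl mesylate 10 (not isolated)
Conditions: MsCl, Et3N, Et2O, 0 °C; filter; MgBr2·OEt2, Et2O, 35 °C
Reagents that add atoms: magnesium bromide, Br[Mg]Br; methanesulfonyl chloride, CS(=O)(=O)Cl (its atoms stay in 10 only)
Why: Sulfonylation of the tertiary cyclopropanol, then cyclopropyl-to-allyl cation ring opening assisted by MgBr2: ionisation is concerted with disrotatory opening in which the C5 arm, trans to the leaving group, turns outward (Woodward–Hoffmann–DePuy rule), so C2 and C5 end cis. Bromide then adds at the primary terminus C14; ring closure onto C6=C7 is geometrically impossible because C5 is trans to C14.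

Step 6
Reactants: 11 (4R)-4-[(2Z,5E)-6-(bromomethyl)-8-[(tert-butyldimethylsilyl)oxy]octa-2,5-dien-2-yl]-2,2-dimethyl-1,3-dioxolane
Product: 12 (4R)-4-[(2Z,5Z)-8-[(tert-butyldimethylsilyl)oxy]-6-methylocta-2,5-dien-2-yl]-2,2-dimethyl-1,3-dioxolane
Conditions: LiBHEt3, THF, −20 → 0 °C
Reagents that add atoms: none
Why: SN2 displacement of a primary allylic bromide by hydride; no bond of the alkene changes, so the cis arrangement of C2 and C5 is kept and now reads Z.

Step 7
Reactants: 12 (4R)-4-[(2Z,5Z)-8-[(tert-butyldimethylsilyl)oxy]-6-methylocta-2,5-dien-2-yl]-2,2-dimethyl-1,3-dioxolane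
Product: 13 (3Z,6Z)-7-[(4R)-2,2-dimethyl-1,3-dioxolan-4-yl]-3-methylocta-3,6-dien-1-ol
Conditions: Bu4NF, THF, 0 °C → rt; aq. NH4Cl
Reagents that add atoms: none
Why: Fluoride cleavage of the primary silyl ether; the acetonide and both alkenes are inert.

Step 8
Reactants: 13 (3Z,6Z)-7-[(4R)-2,2-dimethyl-1,3-dioxolan-4-yl]-3-methylocta-3,6-dien-1-ol
Product: 14 (3Z,6Z)-7-[(4R)-2,2-dimethyl-1,3-dioxolan-4-yl]-3-methylocta-3,6-dienal
Conditions: Dess–Martin periodinane, NaHCO3, CH2Cl2, 0 °C; used at once
Reagents that add atoms: none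
Why: Dess–Martin oxidation under buffered, non-basic conditions, chosen so that the β,γ-unsaturated aldehyde is not drawn into conjugation.

Step 9
Reactants: 14 (3Z,6Z)-7-[(4R)-2,2-dimethyl-1,3-dioxolan-4-yl]-3-methylocta-3,6-dienal
Product: 15 (3R,5Z,8Z)-9-[(4R)-2,2-dimethyl-1,3-dioxolan-4-yl]-5-methyldeca-1,5,8-trien-3-ol
Conditions: Zn(CH=CH2)2, (−)-3-exo-(dimethylamino)isoborneol (10 mol %), toluene, −20 → 0 °C; aq. NH4Cl
Reagents that add atoms: divinylzinc, C=C[Zn]C=C
Why: Amino-alcohol-catalysed enantioselective addition of an alkenylzinc reagent to an aldehyde; this ligand enantiomer directs transfer to the Si face, which gives the R carbinol (C1), and the zinc reagent is not basic enough to isomerise 14.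

Step 10
Reactants: 15 (3R,5Z,8Z)-9-[(4R)-2,2-dimethyl-1,3-dioxolan-4-yl]-5-methyldeca-1,5,8-trien-3-ol; 16 2-(bromomethyl)prop-2-enoic acid
Product: 17 (3R,5Z,8Z)-9-[(4R)-2,2-dimethyl-1,3-dioxolan-4-yl]-5-methyldeca-1,5,8-trien-3-yl 2-(bromomethyl)prop-2-enoate
Conditions: DCC, DMAP (5 mol %), CH2Cl2, −20 → 0 °C
Reagents that add atoms: none
Why: Steglich esterification with retention at C1; low temperature and a small amount of the pyridine catalyst limit its attack on the allylic bromide.

Step 11
Reactants: 17 (3R,5Z,8Z)-9-[(4R)-2,2-dimethyl-1,3-dioxolan-4-yl]-5-methyldeca-1,5,8-trien-3-yl 2-(bromomethyl)prop-2-enoate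
Product: 18 (5R)-3-(bromomethyl)-5-{(2Z,5Z)-6-[(4R)-2,2-dimethyl-1,3-dioxolan-4-yl]-2-methylhepta-2,5-dien-1-yl}furan-2(5H)-one
Conditions: second-generation Grubbs catalyst (5 mol %), 1,4-benzoquinone (10 mol %), CH2Cl2 (0.005 M), 40 °C
Reagents that add atoms: none
Why: Ring-closing metathesis of an allylic acrylate to a butenolide (C10=C11); the ruthenium carbene should start at the vinyl group and close the five-membered ring faster than it engages either trisubstituted alkene, and the quinone suppresses hydride-induced alkene migration.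

Step 12
Reactants: 18 (5R)-3-(bromomethyl)-5-{(2Z,5Z)-6-[(4R)-2,2-dimethyl-1,3-dioxolan-4-yl]-2-methylhepta-2,5-dien-1-yl}furan-2(5H)-one
Product: 19 (5R)-3-(bromomethyl)-5-[(2Z,5Z,7R)-7,8-dihydroxy-2,6-dimethylocta-2,5-dien-1-yl]furan-2(5H)-one
Conditions: AcOH/THF/H2O (3:1:1), 35 °C
Reagents that add atoms: none
Why: Acid hydrolysis of a terminal acetonide; the lactone and the primary allylic bromide should survive a weakly acidic medium that contains no base or good nucleophile.

Step 13
Reactants: 19 (5R)-3-(bromomethyl)-5-[(2Z,5Z,7R)-7,8-dihydroxy-2,6-dimethylocta-2,5-dien-1-yl]furan-2(5H)-one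
Product: 20 (5R)-5-[(2Z,5Z,7R)-7,8-dihydroxy-2,6-dimethylocta-2,5-dien-1-yl]-3-[(tributylstannyl)methyl]furan-2(5H)-one
Conditions: (Bu3Sn)2, Pd2(dba)3 (2 mol %), THF, rt
Reagents that add atoms: hexabutyldistannane, CCCC[Sn](CCCC)(CCCC)[Sn](CCCC)(CCCC)CCCC
Why: Palladium-catalysed stannylation of an allylic bromide with a distannane: oxidative addition gives an allylpalladium complex, transmetalation and reductive elimination at the primary terminus C13 give the conjugated allylstannane. Tin is introduced only after the acidic step.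

Step 14
Reactants: 20 (5R)-5-[(2Z,5Z,7R)-7,8-dihydroxy-2,6-dimethylocta-2,5-dien-1-yl]-3-[(tributylstannyl)methyl]furan-2(5H)-one
Product: 21 (5R)-5-{(2Z,5Z,7R)-7-hydroxy-2,6-dimethyl-8-[(triethylsilyl)oxy]octa-2,5-dien-1-yl}-3-[(tributylstannyl)methyl]furan-2(5H)-one
Conditions: TESCl (1.05 equiv), imidazole, CH2Cl2, −78 °C
Reagents that add atoms: chlorotriethylsilane, CC[Si](Cl)(CC)CC
Why: Selective silylation: the primary C9 hydroxyl should react well before the hindered secondary allylic C8 hydroxyl at low temperature.

Step 15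
Reactants: 22 angelic acid, (2Z)-2-methylbut-2-enoic acid
Product: 23 (2Z)-2-methylbut-2-en-1-ol
Conditions: LiAlH4, Et2O, 0 °C → rt
Reagents that add atoms: none
Why: Hydride reduction of the carboxylic acid at the carbonyl carbon only; the alkene geometry is not touched.

Step 16
Reactants: 23 (2Z)-2-methylbut-2-en-1-ol
Product: 24 [(2S,3R)-2,3-dimethyloxiran-2-yl]methanol
Conditions: Ti(OiPr)4 (10 mol %), diethyl L-(+)-tartrate (12 mol %), tBuOOH, 4 Å molecular sieves, CH2Cl2, −20 °C
Reagents that add atoms: tert-butyl hydroperoxide, CC(C)(C)OO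
Why: Sharpless asymmetric epoxidation; the L-tartrate delivers oxygen to the face that gives the 2S,3R epoxy alcohol, the same sense as established for Z-allylic alcohols such as nerol, and syn addition keeps the two methyl groups trans.

Step 17
Reactants: 24 [(2S,3R)-2,3-dimethyloxiran-2-yl]methanol
Product: 25 (2R,3R)-2,3-dimethyloxirane-2-carboxylic acid
Conditions: TEMPO (20 mol %), PhI(OAc)2, MeCN/H2O (1:1), rt
Reagents that add atoms: water, O
Why: Oxoammonium-mediated oxidation of the primary alcohol through the aldehyde hydrate to the acid; neither stereocentre is touched, and the descriptor at C2 changes from S to R only because the carboxyl group now outranks C3.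

Step 18
Reactants: 21 (5R)-5-{(2Z,5Z,7R)-7-hydroxy-2,6-dimethyl-8-[(triethylsilyl)oxy]octa-2,5-dien-1-yl}-3-[(tributylstannyl)methyl]furan-2(5H)-one; 25 (2R,3R)-2,3-dimethyloxirane-2-carboxylic acid
Product: 26 (2R,3Z,6Z)-3,7-dimethyl-8-{(2R)-5-oxo-4-[(tributylstannyl)methyl]-2,5-dihydrofuran-2-yl}-1-[(triethylsilyl)oxy]octa-3,6-dien-2-yl (2R,3R)-2,3-dimethyloxirane-2-carboxylate
Conditions: DCC, DMAP, CH2Cl2, 0 °C → rt
Reagents that add atoms: none
Why: Steglich esterification; acylation at oxygen keeps the C8 configuration, and the epoxide, the stannane and the silyl ether are inert to the carbodiimide.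

Step 19
Reactants: 26 (2R,3Z,6Z)-3,7-dimethyl-8-{(2R)-5-oxo-4-[(tributylstannyl)methyl]-2,5-dihydrofuran-2-yl}-1-[(triethylsilyl)oxy]octa-3,6-dien-2-yl (2R,3R)-2,3-dimethyloxirane-2-carboxylate
Product: 27 (2R,3Z,6Z)-3,7-dimethyl-1-oxo-8-{(2R)-5-oxo-4-[(tributylstannyl)methyl]-2,5-dihydrofuran-2-yl}octa-3,6-dien-2-yl (2R,3R)-2,3-dimethyloxirane-2-carboxylate
Conditions: (COCl)2, DMSO, CH2Cl2, −78 → −40 °C; then iPr2NEt, −78 → −20 °C; used at once
Reagents that add atoms: none
Why: Swern oxidation applied directly to a primary triethylsilyl ether, which is cleaved and oxidised in one operation; this avoids a free primary alcohol next to the C8 ester (acyl migration), and the hindered amine at low temperature should spare the C8 centre.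

Step 20
Reactants: 27 (2R,3Z,6Z)-3,7-dimethyl-1-oxo-8-{(2R)-5-oxo-4-[(tributylstannyl)methyl]-2,5-dihydrofuran-2-yl}octa-3,6-dien-2-yl (2R,3R)-2,3-dimethyloxirane-2-carboxylate
Product: 28 (3aR,4S,5R,6Z,9Z,11aR)-4-hydroxy-6,10-dimethyl-3-methylidene-2-oxo-2,3,3a,4,5,8,11,11a-octahydrocyclodeca[b]furan-5-yl (2R,3R)-2,3-dimethyloxirane-2-carboxylate (CNP0108157.1)
Conditions: BF3·OEt2 (3 equiv), CH2Cl2 (0.002 M, slow addition of 27), −78 °C; aq. NaHCO3
Reagents that add atoms: none
Why: Lewis-acid-promoted intramolecular SE2' addition of an allylstannane to an aldehyde: C10 attacks C9, the alkene moves to C11=C13 and tin leaves, closing the ten-membered ring. The open antiperiplanar transition state should place the C9 hydroxyl syn to C1, Felkin–Anh addition with the acyloxy group as the polar substituent should make C8/C9 anti, and attack on the butenolide face away from C2 should give the trans lactone.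

## Compound list

1 | methyl 3-hydroxypropanoate | COC(=O)CCO | starting material
2 | methyl 3-[(tert-butyldimethylsilyl)oxy]propanoate | COC(=O)CCO[Si](C)(C)C(C)(C)C | intermediate
3 | methyl (4S)-2,2-dimethyl-1,3-dioxolane-4-carboxylate | COC(=O)[C@@H]1COC(C)(C)O1 | starting material
4 | (4S)-N-methoxy-N,2,2-trimethyl-1,3-dioxolane-4-carboxamide | CON(C)C(=O)[C@@H]1COC(C)(C)O1 | intermediate (not isolated)
5 | 1-[(4S)-2,2-dimethyl-1,3-dioxolan-4-yl]ethan-1-one | CC(=O)[C@@H]1COC(C)(C)O1 | intermediate
6 | but-3-enyl(triphenyl)phosphonium bromide | C=CCC[P+](c1ccccc1)(c1ccccc1)c1ccccc1.[Br-] | starting material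
7 | but-3-enylidene(triphenyl)phosphorane | C=CCC=P(c1ccccc1)(c1ccccc1)c1ccccc1 | intermediate (not isolated)
8 | (4R)-4-[(2Z)-hexa-2,5-dien-2-yl]-2,2-dimethyl-1,3-dioxolane | C=CC/C=C(/C)[C@@H]1COC(C)(C)O1 | intermediate
9 | (1S,2R)-1-{2-[(tert-butyldimethylsilyl)oxy]ethyl}-2-{(2Z)-3-[(4R)-2,2-dimethyl-1,3-dioxolan-4-yl]but-2-en-1-yl}cyclopropan-1-ol (with its 1R,2S cis isomer) | O[C@]1(CCO[Si](C)(C)C(C)(C)C)C[C@H]1C/C=C(/C)[C@@H]2COC(C)(C)O2 | intermediate
10 | methanesulfonate of 9 | CS(=O)(=O)O[C@]1(CCO[Si](C)(C)C(C)(C)C)C[C@H]1C/C=C(/C)[C@@H]2COC(C)(C)O2 | intermediate (not isolated)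
11 | (4R)-4-[(2Z,5E)-6-(bromomethyl)-8-[(tert-butyldimethylsilyl)oxy]octa-2,5-dien-2-yl]-2,2-dimethyl-1,3-dioxolane | CC(C)(C)[Si](C)(C)OCC/C(CBr)=C\C/C=C(/C)[C@@H]1COC(C)(C)O1 | intermediate
12 | (4R)-4-[(2Z,5Z)-8-[(tert-butyldimethylsilyl)oxy]-6-methylocta-2,5-dien-2-yl]-2,2-dimethyl-1,3-dioxolane | CC(C)(C)[Si](C)(C)OCC/C(C)=C\C/C=C(/C)[C@@H]1COC(C)(C)O1 | intermediate
13 | (3Z,6Z)-7-[(4R)-2,2-dimethyl-1,3-dioxolan-4-yl]-3-methylocta-3,6-dien-1-ol | OCC/C(C)=C\C/C=C(/C)[C@@H]1COC(C)(C)O1 | intermediate
14 | (3Z,6Z)-7-[(4R)-2,2-dimethyl-1,3-dioxolan-4-yl]-3-methylocta-3,6-dienal | O=CC/C(C)=C\C/C=C(/C)[C@@H]1COC(C)(C)O1 | intermediate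
15 | (3R,5Z,8Z)-9-[(4R)-2,2-dimethyl-1,3-dioxolan-4-yl]-5-methyldeca-1,5,8-trien-3-ol | C=C[C@H](O)C/C(C)=C\C/C=C(/C)[C@@H]1COC(C)(C)O1 | intermediate
16 | 2-(bromomethyl)prop-2-enoic acid | C=C(CBr)C(=O)O | starting material
17 | (3R,5Z,8Z)-9-[(4R)-2,2-dimethyl-1,3-dioxolan-4-yl]-5-methyldeca-1,5,8-trien-3-yl 2-(bromomethyl)prop-2-enoate | C=C[C@H](OC(=O)C(=C)CBr)C/C(C)=C\C/C=C(/C)[C@@H]1COC(C)(C)O1 | intermediate
18 | (5R)-3-(bromomethyl)-5-{(2Z,5Z)-6-[(4R)-2,2-dimethyl-1,3-dioxolan-4-yl]-2-methylhepta-2,5-dien-1-yl}furan-2(5H)-one | O=C1O[C@H](C/C(C)=C\C/C=C(/C)[C@@H]2COC(C)(C)O2)C=C1CBr | intermediate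
19 | (5R)-3-(bromomethyl)-5-[(2Z,5Z,7R)-7,8-dihydroxy-2,6-dimethylocta-2,5-dien-1-yl]furan-2(5H)-one | O=C1O[C@H](C/C(C)=C\C/C=C(/C)[C@@H](O)CO)C=C1CBr | intermediate
20 | (5R)-5-[(2Z,5Z,7R)-7,8-dihydroxy-2,6-dimethylocta-2,5-dien-1-yl]-3-[(tributylstannyl)methyl]furan-2(5H)-one | O=C1O[C@H](C/C(C)=C\C/C=C(/C)[C@@H](O)CO)C=C1C[Sn](CCCC)(CCCC)CCCC | intermediate
21 | (5R)-5-{(2Z,5Z,7R)-7-hydroxy-2,6-dimethyl-8-[(triethylsilyl)oxy]octa-2,5-dien-1-yl}-3-[(tributylstannyl)methyl]furan-2(5H)-one | O=C1O[C@H](C/C(C)=C\C/C=C(/C)[C@@H](O)CO[Si](CC)(CC)CC)C=C1C[Sn](CCCC)(CCCC)CCCC | intermediate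
22 | angelic acid, (2Z)-2-methylbut-2-enoic acid | C/C=C(/C)C(=O)O | starting material
23 | (2Z)-2-methylbut-2-en-1-ol | C/C=C(/C)CO | intermediate
24 | [(2S,3R)-2,3-dimethyloxiran-2-yl]methanol | OC[C@]1(C)O[C@@H]1C | intermediate
25 | (2R,3R)-2,3-dimethyloxirane-2-carboxylic acid | OC(=O)[C@]1(C)O[C@@H]1C | intermediate
26 | (2R,3Z,6Z)-3,7-dimethyl-8-{(2R)-5-oxo-4-[(tributylstannyl)methyl]-2,5-dihydrofuran-2-yl}-1-[(triethylsilyl)oxy]octa-3,6-dien-2-yl (2R,3R)-2,3-dimethyloxirane-2-carboxylate | O=C1O[C@H](C/C(C)=C\C/C=C(/C)[C@@H](OC(=O)[C@]2(C)O[C@@H]2C)CO[Si](CC)(CC)CC)C=C1C[Sn](CCCC)(CCCC)CCCC | intermediate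
27 | (2R,3Z,6Z)-3,7-dimethyl-1-oxo-8-{(2R)-5-oxo-4-[(tributylstannyl)methyl]-2,5-dihydrofuran-2-yl}octa-3,6-dien-2-yl (2R,3R)-2,3-dimethyloxirane-2-carboxylate | O=C1O[C@H](C/C(C)=C\C/C=C(/C)[C@@H](OC(=O)[C@]2(C)O[C@@H]2C)C=O)C=C1C[Sn](CCCC)(CCCC)CCCC | intermediate
28 | (3aR,4S,5R,6Z,9Z,11aR)-4-hydroxy-6,10-dimethyl-3-methylidene-2-oxo-2,3,3a,4,5,8,11,11a-octahydrocyclodeca[b]furan-5-yl (2R,3R)-2,3-dimethyloxirane-2-carboxylate | C=C1C(=O)O[C@@H]2C/C(C)=C\C/C=C(/C)[C@@H](OC(=O)[C@]3(C)O[C@@H]3C)[C@@H](O)[C@@H]12 | target

## Step count and least certain steps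

Total: 20 steps. Longest linear sequence: 16 steps (steps 2–14 and 18–20, from 3).

**Step 4 (key step).** The most likely failure is inefficient transfer of titanium from cyclohexene to the terminal alkene of 8 in an intermolecular setting. Titanium hydride species could also move the alkenes of the skipped diene. Either would leave 8 unconsumed or scrambled.
Fallback, from 8 back to 9: the titanacyclopropane is made from a Grignard reagent instead of by alkene exchange. Hydroboration of the terminal alkene of 8 with 9-borabicyclo[3.3.1]nonane and oxidation (NaOH, H2O2) would give (4Z)-5-[(4R)-2,2-dimethyl-1,3-dioxolan-4-yl]hex-4-en-1-ol F1. CBr4 and PPh3 would give (4R)-4-[(2Z)-6-bromohex-2-en-2-yl]-2,2-dimethyl-1,3-dioxolane F2, and magnesium in THF the hexenylmagnesium bromide F3. Two equivalents of F3 with 2 and Ti(OiPr)4 (the original Kulinkovich protocol) should give the same cis-cyclopropanol 9, at the cost of one equivalent of F3 lost as the alkane.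

**Step 20.** The most likely failure is competition between activation of the aldehyde and of the epoxy ester by BF3, together with participation of the neighbouring acyloxy carbonyl, which would erode Felkin control at C9 or open the epoxide.
Fallback, from 21 back to 28: the ester is attached after ring closure.
- 4-Methoxybenzyl 2,2,2-trichloroacetimidate with La(OTf)3 (cat.) would give the 4-methoxybenzyl ether F4 of 21.
- Swern oxidation as in step 19 would give the ether aldehyde F5.
- BF3·OEt2 at −78 °C under high dilution would give the macrocyclic hydroxy ether F6.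
- Et3SiOSO2CF3 and 2,6-lutidine would give the C9 silyl ether F7.
- DDQ in buffered CH2Cl2 would give the C8 alcohol F8.
- 25 with DCC and DMAP would give the silylated ester F9.
- HF·pyridine would give 28.

**Step 11.** The most likely failure is diversion of the ruthenium carbene, because the acrylate is a slow partner: ring closure onto C6=C7 or oligomerisation could compete.
Fallback, from 14 back to 18: the butenolide is built by carbonylation.
- Addition of the alkynylzinc reagent from tert-butyldimethyl(prop-2-yn-1-yloxy)silane (ZnEt2, Ti(OiPr)4, and BINOL of the enantiomeric series that delivers to the Si face) to 14 would give the propargylic alcohol F10.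
- NaAlH2(OCH2CH2OMe)2 followed by I2 would give the Z-iodoalkenol F11.
- PdCl2(PPh3)2, CO and K2CO3 would give the silyloxymethyl butenolide F12.
- Bu4NF would give the hydroxymethyl butenolide F13.
- CBr4 and PPh3 would give 18.

**Step 13.** The most likely failure is coupling of the new allylstannane with unreacted bromide on palladium (allyl–allyl coupling), or stannylation at C10 instead of C13.
Fallback, from 15 back to 20: tin is brought in with the acid. Zinc dust and Bu3SnCl in THF/aq. NH4Cl would convert 16 into 2-[(tributylstannyl)methyl]prop-2-enoic acid F14. DCC/DMAP esterification of 15 would give the stannyl acrylate F15, ring-closing metathesis as in step 11 the stannyl butenolide acetonide F16, and pyridinium p-toluenesulfonate in MeOH the diol 20.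

**Step 19.** The most likely failure is incomplete cleavage of the silyl ether under the oxidation conditions, or base-induced epimerisation at C8 during the amine stage.
Fallback, from 26 back to 27: the two events are separated and the amine is avoided. Pyridinium p-toluenesulfonate in MeOH at 0 °C would give the primary alcohol F17, which would be oxidised at once with Dess–Martin periodinane and NaHCO3 to 27.

## Further compounds

F1 | step 4 | (4Z)-5-[(4R)-2,2-dimethyl-1,3-dioxolan-4-yl]hex-4-en-1-ol | OCCC/C=C(/C)[C@@H]1COC(C)(C)O1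
F2 | step 4 | (4R)-4-[(2Z)-6-bromohex-2-en-2-yl]-2,2-dimethyl-1,3-dioxolane | BrCCC/C=C(/C)[C@@H]1COC(C)(C)O1
F3 | step 4 | {(4Z)-5-[(4R)-2,2-dimethyl-1,3-dioxolan-4-yl]hex-4-en-1-yl}magnesium bromide | Br[Mg]CCC/C=C(/C)[C@@H]1COC(C)(C)O1
F4 | step 20 | (5R)-5-{(2Z,5Z,7R)-7-[(4-methoxybenzyl)oxy]-2,6-dimethyl-8-[(triethylsilyl)oxy]octa-2,5-dien-1-yl}-3-[(tributylstannyl)methyl]furan-2(5H)-one | O=C1O[C@H](C/C(C)=C\C/C=C(/C)[C@@H](OCc2ccc(OC)cc2)CO[Si](CC)(CC)CC)C=C1C[Sn](CCCC)(CCCC)CCCC
F5 | step 20 | (2R,3Z,6Z)-2-[(4-methoxybenzyl)oxy]-3,7-dimethyl-8-{(2R)-5-oxo-4-[(tributylstannyl)methyl]-2,5-dihydrofuran-2-yl}octa-3,6-dienal | O=C1O[C@H](C/C(C)=C\C/C=C(/C)[C@@H](OCc2ccc(OC)cc2)C=O)C=C1C[Sn](CCCC)(CCCC)CCCC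
F6 | step 20 | (3aR,4S,5R,6Z,9Z,11aR)-4-hydroxy-5-[(4-methoxybenzyl)oxy]-6,10-dimethyl-3-methylidene-3a,4,5,8,11,11a-hexahydrocyclodeca[b]furan-2(3H)-one | C=C1C(=O)O[C@@H]2C/C(C)=C\C/C=C(/C)[C@@H](OCc3ccc(OC)cc3)[C@@H](O)[C@@H]12
F7 | step 20 | (3aS,4S,5R,6Z,9Z,11aR)-5-[(4-methoxybenzyl)oxy]-6,10-dimethyl-3-methylidene-4-[(triethylsilyl)oxy]-3a,4,5,8,11,11a-hexahydrocyclodeca[b]furan-2(3H)-one | C=C1C(=O)O[C@@H]2C/C(C)=C\C/C=C(/C)[C@@H](OCc3ccc(OC)cc3)[C@@H](O[Si](CC)(CC)CC)[C@@H]12
F8 | step 20 | (3aS,4S,5R,6Z,9Z,11aR)-5-hydroxy-6,10-dimethyl-3-methylidene-4-[(triethylsilyl)oxy]-3a,4,5,8,11,11a-hexahydrocyclodeca[b]furan-2(3H)-one | C=C1C(=O)O[C@@H]2C/C(C)=C\C/C=C(/C)[C@@H](O)[C@@H](O[Si](CC)(CC)CC)[C@@H]12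
F9 | step 20 | C9 triethylsilyl ether of 28 | C=C1C(=O)O[C@@H]2C/C(C)=C\C/C=C(/C)[C@@H](OC(=O)[C@]3(C)O[C@@H]3C)[C@@H](O[Si](CC)(CC)CC)[C@@H]12
F10 | step 11 | (4R,6Z,9Z)-1-[(tert-butyldimethylsilyl)oxy]-10-[(4R)-2,2-dimethyl-1,3-dioxolan-4-yl]-6-methylundeca-6,9-dien-2-yn-4-ol | CC(C)(C)[Si](C)(C)OCC#C[C@H](O)C/C(C)=C\C/C=C(/C)[C@@H]1COC(C)(C)O1
F11 | step 11 | (2Z,4R,6Z,9Z)-1-[(tert-butyldimethylsilyl)oxy]-10-[(4R)-2,2-dimethyl-1,3-dioxolan-4-yl]-2-iodo-6-methylundeca-2,6,9-trien-4-ol | CC(C)(C)[Si](C)(C)OC/C(I)=C/[C@H](O)C/C(C)=C\C/C=C(/C)[C@@H]1COC(C)(C)O1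
F12 | step 11 | (5R)-3-{[(tert-butyldimethylsilyl)oxy]methyl}-5-{(2Z,5Z)-6-[(4R)-2,2-dimethyl-1,3-dioxolan-4-yl]-2-methylhepta-2,5-dien-1-yl}furan-2(5H)-one | O=C1O[C@H](C/C(C)=C\C/C=C(/C)[C@@H]2COC(C)(C)O2)C=C1CO[Si](C)(C)C(C)(C)C
F13 | step 11 | (5R)-5-{(2Z,5Z)-6-[(4R)-2,2-dimethyl-1,3-dioxolan-4-yl]-2-methylhepta-2,5-dien-1-yl}-3-(hydroxymethyl)furan-2(5H)-one | O=C1O[C@H](C/C(C)=C\C/C=C(/C)[C@@H]2COC(C)(C)O2)C=C1CO
F14 | step 13 | 2-[(tributylstannyl)methyl]prop-2-enoic acid | C=C(C[Sn](CCCC)(CCCC)CCCC)C(=O)O
F15 | step 13 | (3R,5Z,8Z)-9-[(4R)-2,2-dimethyl-1,3-dioxolan-4-yl]-5-methyldeca-1,5,8-trien-3-yl 2-[(tributylstannyl)methyl]prop-2-enoate | C=C[C@H](OC(=O)C(=C)C[Sn](CCCC)(CCCC)CCCC)C/C(C)=C\C/C=C(/C)[C@@H]1COC(C)(C)O1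
F16 | step 13 | (5R)-5-{(2Z,5Z)-6-[(4R)-2,2-dimethyl-1,3-dioxolan-4-yl]-2-methylhepta-2,5-dien-1-yl}-3-[(tributylstannyl)methyl]furan-2(5H)-one | O=C1O[C@H](C/C(C)=C\C/C=C(/C)[C@@H]2COC(C)(C)O2)C=C1C[Sn](CCCC)(CCCC)CCCC
F17 | step 19 | (2R,3Z,6Z)-1-hydroxy-3,7-dimethyl-8-{(2R)-5-oxo-4-[(tributylstannyl)methyl]-2,5-dihydrofuran-2-yl}octa-3,6-dien-2-yl (2R,3R)-2,3-dimethyloxirane-2-carboxylate | O=C1O[C@H](C/C(C)=C\C/C=C(/C)[C@@H](OC(=O)[C@]2(C)O[C@@H]2C)CO)C=C1C[Sn](CCCC)(CCCC)CCCC
A1 | alternative 1 | (2R,3Z,6Z)-2-[(4-methoxybenzyl)oxy]-3,7-dimethyl-8-{(2R)-5-oxo-4-[(tributylstannyl)methyl]-2,5-dihydrofuran-2-yl}octa-3,6-dienal | O=C1O[C@H](C/C(C)=C\C/C=C(/C)[C@@H](OCc2ccc(OC)cc2)C=O)C=C1C[Sn](CCCC)(CCCC)CCCC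
A2 | alternative 1 | (3aR,4S,5R,6Z,9Z,11aR)-4-hydroxy-5-[(4-methoxybenzyl)oxy]-6,10-dimethyl-3-methylidene-3a,4,5,8,11,11a-hexahydrocyclodeca[b]furan-2(3H)-one | C=C1C(=O)O[C@@H]2C/C(C)=C\C/C=C(/C)[C@@H](OCc3ccc(OC)cc3)[C@@H](O)[C@@H]12
A3 | alternative 2 | cis-fused decalin (C3–C8 bonded) with tertiary C8 hydroxyl, C4 methanesulfonate, C3 methyl, C6=C7 ring alkene, C1 silyl ether, C9 4-methoxybenzyl ether and C10 3-silyloxyprop-1-en-2-yl group | C=C(CO[Si](C)(C)C(C)(C)C)[C@H]1[C@H](O[Si](C)(C)C(C)(C)C)C[C@]2(C)[C@H](OS(C)(=O)=O)CC=C(C)[C@]2(O)[C@H]1OCc1ccc(OC)cc1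
A4 | alternative 2 | (2Z,5Z)-8-[(tert-butyldimethylsilyl)oxy]-9-{3-[(tert-butyldimethylsilyl)oxy]prop-1-en-2-yl}-10-[(4-methoxybenzyl)oxy]-2,6-dimethylcyclodeca-2,5-dien-1-one (configuration as in the SMILES) | C=C(CO[Si](C)(C)C(C)(C)C)[C@H]1[C@H](O[Si](C)(C)C(C)(C)C)C/C(C)=C\C/C=C(/C)C(=O)[C@H]1OCc1ccc(OC)cc1
A5 | alternative 3 | (1S,2R,3Z)-1-{(2R,3S)-2-[(2Z)-4-chloro-2-methylbut-2-en-1-yl]-4-methylidene-5-oxooxolan-3-yl}-3-methyl-4-(tributylstannyl)-1-[(triethylsilyl)oxy]but-3-en-2-yl (2R,3R)-2,3-dimethyloxirane-2-carboxylate | ClC/C=C(/C)C[C@H]1OC(=O)C(=C)[C@@H]1[C@H](O[Si](CC)(CC)CC)[C@H](OC(=O)[C@]2(C)O[C@@H]2C)/C(C)=C\[Sn](CCCC)(CCCC)CCCC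
A6 | alternative 3 | (3aS,4S,5R,6Z,9Z,11aR)-6,10-dimethyl-3-methylidene-2-oxo-4-[(triethylsilyl)oxy]-2,3,3a,4,5,8,11,11a-octahydrocyclodeca[b]furan-5-yl (2R,3R)-2,3-dimethyloxirane-2-carboxylate | C=C1C(=O)O[C@@H]2C/C(C)=C\C/C=C(/C)[C@@H](OC(=O)[C@]3(C)O[C@@H]3C)[C@@H](O[Si](CC)(CC)CC)[C@@H]12
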